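The numbers in the tables are simulated for substances that don't exist, and the scatter is random.

The blue run was the flask I read first, since the violet flask had the same charge and was asked about at a later time.

| flask | starting material | coupling partner | catalyst | time |
|---|---|---|---|---|
| blue | 80.0 mM | 160 mM | 1.60 mM |  |
| grey | 48.0 mM | 128 mM | 1.60 mM |  |
| green | 80.0 mM | 160 mM | 4.80 mM |  |
| amber | 160 mM | 160 mM | 1.60 mM |  |
| violet | 80.0 mM | 160 mM | 1.60 mM | 34 min |

| blue run: time / min | blue run: [target] / mM | grey run: time / min | grey run: [target] / mM | green run: time / min | green run: [target] / mM | amber run: time / min | amber run: [target] / mM |
|---|---|---|---|---|---|---|---|
| 0.68 | 2.3 | 0.68 | 2.6 | 0.68 | 18.2 | 0.68 | 0.6 |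
| 1.5 | 4.6 | 1.5 | 4.0 | 1.5 | 36.3 | 1.5 | 2.5 |
| 3.4 | 9.7 | 3.4 | 8.2 | 3.4 | 73.4 | 3.4 | 8.7 |
| 7.6 | 21.6 | 7.6 | 19.1 | 7.6 | 79.7 | 7.6 | 20.5 |
| 17 | 44.9 | 17 | 38.7 | 17 | 79.0 | 17 | 42.0 |

(readings scatter by 0.8 mM)

- Overall: starting material + coupling partner -> target, with catalyst as catalyst.
- Constant volume, constant temperature.
- What is held in complexes is read along with the free species.
- "The second partner" is coupling partner.
- An order is taken over about fifteen percent of the charge, up and down.

- apparent order in [starting material] of the starting rate, round the charge of the blue run (the rate where two percent of its starting material have turned into target) (one fixed amount of target, the same in the runs compared)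
- apparent order in [coupling partner] of the starting rate, round the charge of the blue run (the rate where two percent of its starting material have turned into target)
- the grey run starts with 32.0 mM less of starting material and of coupling partner than the blue run, and with no target. Compared where both hold the same amount of starting material, once fifteen percent of what the grey run was charged with has turned into target, is the grey run faster, slower or alike (within a tenth)?
- target in the violet run at 34 min, as a share of the starting material charged
- which of these the readings show (two substrates go astray together / a little impurity takes part of the catalyst at once / the substrate is lost by itself / the substrate pairs with itself)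

From the blue run I took one number. Its target stood at 44.9 mM after 17 min, an average rate of 2.64 mM/min. Starting material was the limiting reagent, its 80.0 mM being less than the 160 mM of coupling partner, and that charge divided by the average rate gave 30.3 min. I called this the clearing time: the time a flask takes to turn its whole charge if it keeps that average rate.

I then solved the violet flask at both ends. At the zero-order end the rate owes nothing to [starting material], so target climbs in a straight line; the violet flask, asked about at 34 min, later than the clearing time, then stands at the ceiling of 100% of its charge. At the first-order end the rate follows [starting material], and the blue run kept 43.9% of its charge at 17 min. The violet time is twice that, so the same share is taken again, leaving 19.3% and putting target at 80.7%.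

The readings placed the violet flask near the top end. The amber run, charged with twice the starting material of the blue run and the same coupling partner, read 42.0 mM at 17 min, less than the blue run's 44.9 mM, whereas at the first-order end the larger charge reads higher. But the blue run's average did sag, from 2.84 mM/min up to 7.6 min to 2.64 mM/min up to 17 min, so I committed to a share below the ceiling, though closer to it than to 80.7%.

The forecast gave 94%, with a range of 85% to 99%, holding that “the order in starting material is about zero”. It put the orders at −0.1 in [starting material] and 0.8 in [coupling partner], called the grey run alike, and chose: a little impurity takes part of the catalyst at once.

The violet run gave 97.2% at 34 min, inside the forecast's range, with orders of −0.058 and 0.44 and the grey run alike; but the readings showed that the substrate pairs with itself.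

    catalyst + starting material ⇌ catalyst-substrate complex, settled at all times (106.0 /M)
    catalyst + coupling partner ⇌ catalyst-reagent complex, settled at all times (10.20 /M)
    catalyst-substrate complex + catalyst-reagent complex → target + 2 catalyst (7260 /M/min)
    2 starting material ⇌ idle substrate dimer, settled at all times (27.30 /M)

At one fixed small amount of target, the amber run went at 0.92 of the blue run's rate. At 34 min the violet run was 3.70 min past its clearing time, and its target still stood 2.80% of the charge short of the whole. Divided by 9.0, the factor by which the green run outran the blue run at that same amount, the clearing time came to 3.37 min for the green run, whose target read 73.4 mM at 3.4 min.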